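## Retrosynthetic overview

1. The C3–O ester bond is made last but one, by Pd-catalysed allylic C–H esterification of a 2-methylene spiroketal lactone with silyl-protected (S)-3-hydroxy-2,2-dimethylbutanoic acid (fragment C); desilylation ends the route.
2. The spiro-lactone ring (fourth ring) comes from Negishi coupling of a lactone-derived ketene acetal phosphate with the zinc homoenolate of (R)-Roche ester (fragment B), then acid-triggered spirolactonisation.
3. The oxolane ring (third ring, first as a γ-lactone) comes from carboxylate-directed Pd-catalysed γ-methyl C–H lactonisation of a bicyclic keto acid; the ketone then becomes the exocyclic methylene.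
4. The cyclobutane (second ring) is closed on a cyclohexenone (fragment A) by anti cuprate methylation and 4-exo-tet enolate alkylation.
5. The cyclohexenone (first ring) comes from an organocatalytic Michael/aldol sequence of 3-silyloxypropanal with methyl vinyl ketone, then Mukaiyama–Michael/Saegusa introduction of the acetate arm.

Assumption: the spiroketal configuration of the target is the thermodynamically preferred one (lactone methyl cis to the C–CH2 branch of the ketal carbon), so acid equilibration in step 14 delivers it.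

Locants used below: bicyclo[3.1.1]heptane C1 and C5 are the bridgeheads, C2–C4 the three-carbon bridge, C6 the quaternary one-carbon bridge, C7 the CH2 bridge.

## Route

Step 1
Reactants: 1 propane-1,3-diol
Product: 2 3-[(tert-butyldimethylsilyl)oxy]propan-1-ol
Conditions: NaH (1.0 equiv), THF, 23 °C; then TBSCl (1.0 equiv)
Reagents that add atoms: tert-butyldimethylsilyl chloride, CC(C)(C)[Si](C)(C)Cl
Why: Monosilylation of the symmetrical diol through its sparingly soluble monosodium alkoxide (O-silylation) stops cleanly at the mono ether.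

Step 2
Reactants: 2 3-[(tert-butyldimethylsilyl)oxy]propan-1-ol
Product: 3 3-[(tert-butyldimethylsilyl)oxy]propanal
Conditions: TEMPO (10 mol %), PhI(OAc)2, CH2Cl2, 23 °C
Reagents that add atoms: none
Why: Nitroxyl-catalysed oxidation with a hypervalent iodine co-oxidant stops at the aldehyde and leaves the silyl ether alone.

Step 3
Reactants: 3 3-[(tert-butyldimethylsilyl)oxy]propanal; 4 but-3-en-2-one
Product: 6 (4R)-4-{[(tert-butyldimethylsilyl)oxy]methyl}cyclohex-2-en-1-one, via keto aldehyde 5 (not isolated)
Conditions: 4 (1.5 equiv), (S)-α,α-diphenylprolinol trimethylsilyl ether (10 mol %), ethyl 3,4-dihydroxybenzoate (20 mol %), neat, 4 °C; then p-TsOH·H2O (20 mol %), toluene, 40 °C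
Reagents that add atoms: none
Why: Enamine-mediated Michael addition (Hayashi–Jørgensen catalyst) takes place on the enamine face remote from the diphenyl(silyloxy)methyl group and sets the (S) α-centre of 5, which becomes C4 (R) of the enone after acid-catalysed intramolecular aldol condensation, the only closure that gives a six-membered ring.

Step 4
Reactants: 6 (4R)-4-{[(tert-butyldimethylsilyl)oxy]methyl}cyclohex-2-en-1-one
Product: 7 (4R)-4-(bromomethyl)cyclohex-2-en-1-one
Conditions: Ph3PBr2, CH2Cl2, 0 → 23 °C
Reagents that add atoms: triphenylphosphine dibromide, BrP(Br)(c1ccccc1)(c1ccccc1)c1ccccc1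
Why: Ph3PBr2 converts a primary silyl ether directly into the bromide (Appel-type SN2 at the primary carbon), so the stereocentre and the enone are untouched.

Step 5
Reactants: 8 tert-butyl acetate
Product: 9 tert-butyl[(1-tert-butoxyethenyl)oxy]dimethylsilane
Conditions: LiN(i-Pr)2, THF, −78 °C; then TBSCl, HMPA, −78 → 0 °C
Reagents that add atoms: tert-butyldimethylsilyl chloride, CC(C)(C)[Si](C)(C)Cl
Why: O-silylation of the kinetically formed ester enolate gives the ketene silyl acetal, a neutral acetate-enolate equivalent.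

Step 6
Reactants: 7 (4R)-4-(bromomethyl)cyclohex-2-en-1-one; 9 tert-butyl[(1-tert-butoxyethenyl)oxy]dimethylsilane
Product: 11 tert-butyl 2-[(6R)-6-(bromomethyl)-3-oxocyclohex-1-en-1-yl]acetate, via silyl enol ether 10 (not isolated)
Conditions: 9 (1.3 equiv), TBSOTf (5 mol %), CH2Cl2, −78 °C; then Et3N, Pd(OAc)2 (1.1 equiv), MeCN, 23 → 40 °C
Reagents that add atoms: none
Why: Mukaiyama–Michael addition with silyl transfer gives the regiodefined silyl enol ether (the transient C3 centre is trans to CH2Br and is erased), and Saegusa–Ito oxidation restores the C2–C3 double bond, so the enone is β-functionalised with the C4 centre intact.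

Step 7
Reactants: 11 tert-butyl 2-[(6R)-6-(bromomethyl)-3-oxocyclohex-1-en-1-yl]acetate
Product: 13 tert-butyl 2-[(1R,5S,6R)-6-methyl-2-oxobicyclo[3.1.1]heptan-6-yl]acetate, via lithium enolate 12 (not isolated)
Conditions: Me2CuLi (1.15 equiv), Et2O, −78 → −30 °C; then THF/HMPA, −30 → 23 °C
Reagents that add atoms: lithium dimethylcuprate, [Li+].C[Cu-]C
Why: Gilman cuprate 1,4-addition occurs anti to the pseudoaxial bromomethyl group and sets the quaternary centre (methyl trans, acetate arm cis to CH2Br), and the regiodefined enolate then closes the cyclobutane by intramolecular 4-exo-tet alkylation on the face of CH2Br, which fixes both bridgeheads and puts the methyl over the C2–C4 bridge.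

Step 8
Reactants: 13 tert-butyl 2-[(1R,5S,6R)-6-methyl-2-oxobicyclo[3.1.1]heptan-6-yl]acetate
Product: 14 2-[(1R,5S,6R)-6-methyl-2-oxobicyclo[3.1.1]heptan-6-yl]acetic acid
Conditions: CF3CO2H/CH2Cl2 (1:4), 0 → 23 °C
Reagents that add atoms: none
Why: Acidolysis of the tert-butyl ester (loss of isobutene) frees the acid without base, which avoids retro-Michael opening of the δ-keto ester cyclobutane.

Step 9
Reactants: 14 2-[(1R,5S,6R)-6-methyl-2-oxobicyclo[3.1.1]heptan-6-yl]acetic acid
Product: 15 (1R,5S,6S)-spiro[bicyclo[3.1.1]heptane-6,3'-oxolane]-2,5'-dione (lactone O–CH2 over the C2–C4 bridge)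
Conditions: Pd(OAc)2 (10 mol %), N-acetyl-β-alanine (20 mol %), t-BuOOH (aq., 3 equiv), CsHCO3 (0.5 equiv), (CF3)2CHOH, 60 °C
Reagents that add atoms: none
Why: Carboxylate-directed C(sp3)–H lactonisation: divalent palladium cyclometalates the only γ-methyl group through a six-membered palladacycle (concerted metalation–deprotonation), the peroxide oxidises it to tetravalent palladium and C–O reductive elimination closes the γ-lactone, while the tertiary strained bridgehead C–H bonds do not compete and no stereocentre changes.

Step 10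
Reactants: 15 (1R,5S,6S)-spiro[bicyclo[3.1.1]heptane-6,3'-oxolane]-2,5'-dione
Product: 16 (1S,5S,6S)-2-methylidenespiro[bicyclo[3.1.1]heptane-6,3'-oxolan]-5'-one
Conditions: Zn, CH2Br2, TiCl4, THF/CH2Cl2, 0 → 23 °C
Reagents that add atoms: dibromomethane, BrCBr
Why: Lombardo–Takai methylenation is non-basic and ketone-selective, so the hindered enolisable ketone is methylenated while the lactone and the base-sensitive cyclobutane survive.

Step 11
Reactants: 17 methyl (2R)-3-hydroxy-2-methylpropanoate
Product: 18 methyl (2S)-3-iodo-2-methylpropanoate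
Conditions: I2, PPh3, imidazole, CH2Cl2, 0 → 23 °C
Reagents that add atoms: iodine, II
Why: Appel iodination of the primary alcohol does not touch the α-stereocentre (the descriptor changes only through the priority rules).

Step 12
Reactants: 18 methyl (2S)-3-iodo-2-methylpropanoate
Product: 19 iodo[(2S)-3-methoxy-2-methyl-3-oxopropyl]zinc
Conditions: Zn dust (activated with 1,2-dibromoethane and Me3SiCl), DMF, 23 °C
Reagents that add atoms: zinc, [Zn]
Why: Direct insertion of activated zinc into the primary C–I bond gives the chelation-stabilised β-zincio ester (zinc homoenolate) without racemisation or β-elimination.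

Step 13
Reactants: 16 (1S,5S,6S)-2-methylidenespiro[bicyclo[3.1.1]heptane-6,3'-oxolan]-5'-one; 19 iodo[(2S)-3-methoxy-2-methyl-3-oxopropyl]zinc
Product: 21 methyl (2R)-2-methyl-3-[(1S,5S)-2-methylidene-2'H-spiro[bicyclo[3.1.1]heptane-6,3'-furan]-5'-yl]propanoate, via ketene acetal phosphate 20 (not isolated)
Conditions: KN(SiMe3)2, (PhO)2P(O)Cl, HMPA, THF, −78 °C; then 19 (2 equiv), Pd(PPh3)4 (5 mol %), THF/DMF, 23 → 45 °C
Reagents that add atoms: none
Why: Kinetic lactone enolisation with in situ O-phosphorylation gives the ketene acetal phosphate, whose C–O bond adds oxidatively to zerovalent palladium and undergoes sp2–sp3 Negishi coupling with the alkylzinc, forming the C–C bond at the future spiro carbon with no stereocentre affected.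

Step 14
Reactants: 21 methyl (2R)-2-methyl-3-[(1S,5S)-2-methylidene-2'H-spiro[bicyclo[3.1.1]heptane-6,3'-furan]-5'-yl]propanoate
Product: 23 spiroketal lactone (2-methylidenebicyclo[3.1.1]heptane spiro-fused at C6 to an oxolane whose ketal carbon carries the (3R)-3-methyl-γ-butyrolactone; all centres as in the target), via potassium carboxylate 22 (not isolated)
Conditions: KOSiMe3, THF, 23 °C; then PPTS (2 equiv), CH2Cl2, 23 °C
Reagents that add atoms: potassium trimethylsilanolate, C[Si](C)(C)[O-].[K+]
Why: Anhydrous ester cleavage followed by mild acid protonates the enol ether to an oxocarbenium ion that the carboxylic acid traps (5-exo spirolactonisation), and the spiro centre equilibrates under the acid to the isomer with the lactone methyl cis to the C–CH2 branch, which is the target configuration.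

Step 15
Reactants: 24 methyl 3-oxobutanoate
Product: 25 methyl 2,2-dimethyl-3-oxobutanoate
Conditions: MeI (2.5 equiv), K2CO3, acetone, reflux
Reagents that add atoms: iodomethane, CI
Why: Double C-alkylation of the β-keto ester runs to the gem-dimethyl compound, which can no longer enolise between the carbonyls.

Step 16
Reactants: 25 methyl 2,2-dimethyl-3-oxobutanoate
Product: 26 methyl (3S)-3-hydroxy-2,2-dimethylbutanoate
Conditions: H2 (50 atm), RuCl2[(S)-BINAP] (0.5 mol %), MeOH, 50 °C
Reagents that add atoms: none
Why: Noyori asymmetric hydrogenation of the chelated β-keto ester with the (S)-BINAP ruthenium catalyst gives the (S)-carbinol, the same sense as for methyl acetoacetate.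

Step 17
Reactants: 26 methyl (3S)-3-hydroxy-2,2-dimethylbutanoate
Product: 27 methyl (3S)-3-[(tert-butyldimethylsilyl)oxy]-2,2-dimethylbutanoate
Conditions: TBSOTf, 2,6-lutidine, CH2Cl2, 0 °C
Reagents that add atoms: tert-butyldimethylsilyl trifluoromethanesulfonate, CC(C)(C)[Si](C)(C)OS(=O)(=O)C(F)(F)F
Why: The silyl triflate silylates the hindered secondary alcohol under non-nucleophilic base conditions.

Step 18
Reactants: 27 methyl (3S)-3-[(tert-butyldimethylsilyl)oxy]-2,2-dimethylbutanoate
Product: 28 (3S)-3-[(tert-butyldimethylsilyl)oxy]-2,2-dimethylbutanoic acid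
Conditions: LiOH, THF/MeOH/H2O, 50 °C; then aq. HCl to pH 3
Reagents that add atoms: lithium hydroxide, [Li+].[OH-]
Why: Saponification of the methyl ester of an α-quaternary acid has no α-hydrogen to epimerise and leaves the secondary silyl ether in place.

Step 19
Reactants: 23 spiroketal lactone; 28 (3S)-3-[(tert-butyldimethylsilyl)oxy]-2,2-dimethylbutanoic acid
Product: 29 O-tert-butyldimethylsilyl ether of the target (ester oxygen at C3 trans to the C6 bridge)
Conditions: Pd(OAc)2 (10 mol %), 1,2-bis(phenylsulfinyl)ethane (10 mol %), 1,4-benzoquinone (2 equiv), 28 (2 equiv), 4 Å MS, 1,4-dioxane, 45 °C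
Reagents that add atoms: none
Why: Proposed new method: the sulfoxide-ligated divalent palladium carboxylate of 28 cleaves a C3–H bond of the 2-methylenebicyclo[3.1.1]heptane from the alkene face anti to the CH2O arm of the C6 bridge to give a π-allylpalladium carboxylate, and quinone-induced inner-sphere C–O reductive elimination at the ring terminus delivers the ester syn to palladium, i.e. trans to the C6 bridge, with the exocyclic alkene retained; the closest known reactions are sulfoxide-promoted allylic C–H esterification of terminal alkenes and Pd-catalysed allylic acetoxylation of β-pinene, neither shown for a 1,1-disubstituted alkene with an α-quaternary acid as fragment-coupling partner.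

Step 20
Reactants: 29 O-tert-butyldimethylsilyl ether of the target
Product: 30 target CNP0212779.5
Conditions: HF·pyridine, pyridine/THF, 0 → 23 °C
Reagents that add atoms: none
Why: Buffered fluoride removes the secondary silyl ether without touching the allylic ester, the spiroketal lactone or the exocyclic alkene.

## Compound list

1 | propane-1,3-diol | OCCCO | starting material
2 | 3-[(tert-butyldimethylsilyl)oxy]propan-1-ol | CC(C)(C)[Si](C)(C)OCCCO | intermediate
3 | 3-[(tert-butyldimethylsilyl)oxy]propanal | CC(C)(C)[Si](C)(C)OCCC=O | intermediate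
4 | but-3-en-2-one | CC(=O)C=C | starting material
5 | (2S)-2-{[(tert-butyldimethylsilyl)oxy]methyl}-5-oxohexanal | CC(=O)CC[C@@H](CO[Si](C)(C)C(C)(C)C)C=O | intermediate (not isolated)
6 | (4R)-4-{[(tert-butyldimethylsilyl)oxy]methyl}cyclohex-2-en-1-one | O=C1CC[C@@H](CO[Si](C)(C)C(C)(C)C)C=C1 | intermediate
7 | (4R)-4-(bromomethyl)cyclohex-2-en-1-one | O=C1CC[C@@H](CBr)C=C1 | intermediate
8 | tert-butyl acetate | CC(=O)OC(C)(C)C | starting material
9 | tert-butyl[(1-tert-butoxyethenyl)oxy]dimethylsilane | C=C(OC(C)(C)C)O[Si](C)(C)C(C)(C)C | intermediate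
10 | tert-butyl 2-[(1R,6R)-6-(bromomethyl)-3-[(tert-butyldimethylsilyl)oxy]cyclohex-2-en-1-yl]acetate (trans) | CC(C)(C)[Si](C)(C)OC1=C[C@@H](CC(=O)OC(C)(C)C)[C@H](CBr)CC1 | intermediate (not isolated)
11 | tert-butyl 2-[(6R)-6-(bromomethyl)-3-oxocyclohex-1-en-1-yl]acetate | O=C1CC[C@@H](CBr)C(CC(=O)OC(C)(C)C)=C1 | intermediate
12 | lithium (3S,4R)-4-(bromomethyl)-3-(2-tert-butoxy-2-oxoethyl)-3-methylcyclohex-1-en-1-olate | [Li+].[O-]C1=C[C@](C)(CC(=O)OC(C)(C)C)[C@H](CBr)CC1 | intermediate (not isolated)
13 | tert-butyl 2-[(1R,5S,6R)-6-methyl-2-oxobicyclo[3.1.1]heptan-6-yl]acetate (methyl over the C2–C4 bridge) | O=C1CC[C@H]2C[C@@H]1[C@]2(C)CC(=O)OC(C)(C)C | intermediate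
14 | 2-[(1R,5S,6R)-6-methyl-2-oxobicyclo[3.1.1]heptan-6-yl]acetic acid | O=C1CC[C@H]2C[C@@H]1[C@]2(C)CC(=O)O | intermediate
15 | (1R,5S,6S)-spiro[bicyclo[3.1.1]heptane-6,3'-oxolane]-2,5'-dione | O=C1CC[C@H]2C[C@@H]1[C@@]21COC(=O)C1 | intermediate
16 | (1S,5S,6S)-2-methylidenespiro[bicyclo[3.1.1]heptane-6,3'-oxolan]-5'-one | C=C1CC[C@H]2C[C@@H]1[C@@]21COC(=O)C1 | intermediate
17 | methyl (2R)-3-hydroxy-2-methylpropanoate | OC[C@@H](C)C(=O)OC | starting material
18 | methyl (2S)-3-iodo-2-methylpropanoate | IC[C@@H](C)C(=O)OC | intermediate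
19 | iodo[(2S)-3-methoxy-2-methyl-3-oxopropyl]zinc | I[Zn]C[C@@H](C)C(=O)OC | intermediate
20 | (1S,5S)-2-methylidene-2'H-spiro[bicyclo[3.1.1]heptane-6,3'-furan]-5'-yl diphenyl phosphate (core as in 16) | C=C1CC[C@H]2C[C@@H]1[C@@]21COC(OP(=O)(Oc3ccccc3)Oc3ccccc3)=C1 | intermediate (not isolated)
21 | methyl (2R)-2-methyl-3-[(1S,5S)-2-methylidene-2'H-spiro[bicyclo[3.1.1]heptane-6,3'-furan]-5'-yl]propanoate (core as in 16) | C=C1CC[C@H]2C[C@@H]1[C@@]21COC(C[C@@H](C)C(=O)OC)=C1 | intermediate
22 | potassium (2R)-2-methyl-3-[(1S,5S)-2-methylidene-2'H-spiro[bicyclo[3.1.1]heptane-6,3'-furan]-5'-yl]propanoate | C=C1CC[C@H]2C[C@@H]1[C@@]21COC(C[C@@H](C)C(=O)[O-])=C1.[K+] | intermediate (not isolated)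
23 | spiroketal lactone: target skeleton without the C3 ester (C3 is CH2), all centres as in the target | C=C1CC[C@H]2C[C@@H]1[C@@]21CO[C@@]2(C[C@@H](C)C(=O)O2)C1 | intermediate
24 | methyl 3-oxobutanoate | CC(=O)CC(=O)OC | starting material
25 | methyl 2,2-dimethyl-3-oxobutanoate | CC(=O)C(C)(C)C(=O)OC | intermediate
26 | methyl (3S)-3-hydroxy-2,2-dimethylbutanoate | COC(=O)C(C)(C)[C@H](C)O | intermediate
27 | methyl (3S)-3-[(tert-butyldimethylsilyl)oxy]-2,2-dimethylbutanoate | COC(=O)C(C)(C)[C@H](C)O[Si](C)(C)C(C)(C)C | intermediate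
28 | (3S)-3-[(tert-butyldimethylsilyl)oxy]-2,2-dimethylbutanoic acid | OC(=O)C(C)(C)[C@H](C)O[Si](C)(C)C(C)(C)C | intermediate
29 | O-tert-butyldimethylsilyl ether of the target | C=C1[C@@H](OC(=O)C(C)(C)[C@H](C)O[Si](C)(C)C(C)(C)C)C[C@H]2C[C@@H]1[C@@]21CO[C@@]2(C[C@@H](C)C(=O)O2)C1 | intermediate
30 | target CNP0212779.5 | C=C1[C@@H](OC(=O)C(C)(C)[C@H](C)O)C[C@H]2C[C@@H]1[C@@]21CO[C@@]2(C[C@@H](C)C(=O)O2)C1 | target

## Step count and weak points

Total step count: 20.
Longest linear sequence: 13 steps (1, 2, 3, 4, 6, 7, 8, 9, 10, 13, 14, 19, 20), from propane-1,3-diol.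

Steps most likely to fail:

**Step 7 (cuprate addition and cyclobutane closure in one flask).** The CH2 between the enone and the ester is acidic and may be deprotonated by the cuprate. The 4-exo-tet closure is slow. Base left at the end could open the new δ-keto ester cyclobutane by retro-Michael reaction. Fallback: set out from 11 and separate the two events. Me2CuLi with Me3SiCl in THF at −78 °C gives tert-butyl 2-[(1S,6R)-6-(bromomethyl)-1-methyl-3-[(trimethylsilyl)oxy]cyclohex-2-en-1-yl]acetate F1, which is isolated. One equivalent of anhydrous fluoride (Bu4N[Ph3SiF2], THF, 0 → 23 °C) then frees a metal-free enolate that closes the ring and leaves no base behind. The route is rejoined at 13.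

**Step 9 (γ-methyl C–H lactonisation).** Turnover may be low on this hindered acid, and peroxide may oxidise the ketone side. Fallback: set out from 11 and bring the oxygenated carbon in as a silylmethyl group instead of oxidising a methyl C–H bond. (i-PrO)Me2SiCH2MgCl with CuI (cat.) adds anti to the bromomethyl group and the enolate closes the cyclobutane as in step 7, giving tert-butyl 2-[(1R,5S,6S)-6-{[dimethyl(propan-2-yloxy)silyl]methyl}-2-oxobicyclo[3.1.1]heptan-6-yl]acetate F2. Tamao oxidation (H2O2, KF, KHCO3, THF/MeOH) gives tert-butyl 2-[(1R,5S,6S)-6-(hydroxymethyl)-2-oxobicyclo[3.1.1]heptan-6-yl]acetate F3. CF3CO2H then cleaves the tert-butyl ester and closes the lactone. The route is rejoined at 15.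

**Step 19 (proposed allylic C–H esterification).** The hindered carboxylate may react slowly. C–O bond formation could occur at the exocyclic CH2 terminus and give the endocyclic alkene isomer. Acid and palladium could trigger pinene-type skeletal rearrangement. Fallback with known chemistry: set out from 23. SeO2 (cat.) with t-BuOOH in CH2Cl2 hydroxylates C3 on the face away from the C6 bridge (as in β-pinene to trans-pinocarveol) and gives the allylic alcohol 3-hydroxy-23 F4. Yamaguchi esterification with 28 (2,4,6-trichlorobenzoyl chloride, Et3N, DMAP, toluene) gives the ester with retention. The route is rejoined at 29.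

## Further compounds

F1 | step 7 | tert-butyl 2-[(1S,6R)-6-(bromomethyl)-1-methyl-3-[(trimethylsilyl)oxy]cyclohex-2-en-1-yl]acetate | C[Si](C)(C)OC1=C[C@](C)(CC(=O)OC(C)(C)C)[C@H](CBr)CC1
F2 | step 9 | tert-butyl 2-[(1R,5S,6S)-6-{[dimethyl(propan-2-yloxy)silyl]methyl}-2-oxobicyclo[3.1.1]heptan-6-yl]acetate | O=C1CC[C@H]2C[C@@H]1[C@]2(C[Si](C)(C)OC(C)C)CC(=O)OC(C)(C)C
F3 | step 9 | tert-butyl 2-[(1R,5S,6S)-6-(hydroxymethyl)-2-oxobicyclo[3.1.1]heptan-6-yl]acetate | O=C1CC[C@H]2C[C@@H]1[C@]2(CO)CC(=O)OC(C)(C)C
F4 | step 19 | 3-hydroxy derivative of 23 (hydroxyl trans to the C6 bridge) | C=C1[C@@H](O)C[C@H]2C[C@@H]1[C@@]21CO[C@@]2(C[C@@H](C)C(=O)O2)C1
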